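Numbering: C7 is the dioxane CH carrying ring A (trimethoxyphenyl) and O7, C8 the CH carrying methyl C9 and O8; ring B holds O7 on C3' and O8 on C4'. Everything rests on cutting C7–C8 and C7–ring A: the chain C9–C8–C7, in which C8 and C7 are adjacent CH centres each bearing one oxygen (C7 also ring A), is grown carbon by carbon on a boronic ester of (1S,2S)-1,2-dicyclohexylethane-1,2-diol. In one operation the key step inserts C7 between C8 and boron and arylates it, setting C7 threo to C8. Its precursor is the (S)-1-aryloxyethyl boronate whose O8 already joins C8 to C4' of a 2-bromo-6-methoxy-4-(1,3-dioxolan-2-yl)phenyl ring B.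

Key step: step 6

Remark on stereochemistry: the sense of induction is taken from the established behaviour of boronic esters of C2-symmetric diols, where the (S,S)-diol gives the (αR)-chloro boronate (Cl > C > B). On that basis the (S,S) director gives (8S) in 11 (boron ranks below methyl; spatially the target geometry) and (7R,8R) after the second cycle and oxidation, so the target (2R,3R)-trans-dioxane needs no change of antipode.

Remark on the precursor: the formyl group of ring B is carried as a 1,3-dioxolane instead of an open dimethyl acetal. An open acetal of an electron-rich benzaldehyde would be at risk toward ZnCl2, the Grignard reagent and silica, whereas the cyclic acetal should tolerate them and still fall to dilute acid.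

Remark on the carbenoid: (dichloromethyl)lithium cannot be stored or warmed, so it is generated twice from dichloromethane 4. It is numbered 5 as the intermediate of step 2; in step 6 it is the reagent made in the flask from 4 and n-BuLi and used up there.

Step 1
Reactants: 1 methylboronic acid; 2 (1S,2S)-1,2-dicyclohexylethane-1,2-diol
Product: 3 (4S,5S)-4,5-dicyclohexyl-2-methyl-1,3,2-dioxaborolane
Conditions: MgSO4, Et2O, rt
Reagents that add atoms: none
Why: Boronic esterification of a boronic acid by a 1,2-diol is driven to the five-membered cyclic ester by removal of water and leaves the diol stereocentres untouched.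

Step 2
Reactants: 3 (4S,5S)-4,5-dicyclohexyl-2-methyl-1,3,2-dioxaborolane; 4 dichloromethane
Product: 7 (4S,5S)-2-[(1R)-1-chloroethyl]-4,5-dicyclohexyl-1,3,2-dioxaborolane, via (dichloromethyl)lithium 5 (not isolated), via lithium dichloromethyl(methyl)borate 6 (not isolated)
Conditions: n-BuLi, THF, −100 °C; add 3; ZnCl2 (1 equiv), −100 °C → rt; crude product used directly
Reagents that add atoms: none
Why: Matteson homologation, in which the carbenoid adds to boron and the ZnCl2-assisted 1,2-shift of methyl expels the chloride singled out by the (S,S)-diol, should set C8 as the (R)-chloride.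

Step 3
Reactants: 8 5-bromovanillin
Product: 9 2-bromo-4-(1,3-dioxolan-2-yl)-6-methoxyphenol
Conditions: HOCH2CH2OH, p-TsOH·H2O (cat.), toluene, reflux, Dean–Stark; Et3N quench
Reagents that add atoms: ethylene glycol, OCCO
Why: Acid-catalysed acetalisation with azeotropic removal of water masks the aldehyde as a cyclic acetal, leaves the phenol free and makes the derived phenoxide more nucleophilic than that of the aldehyde.

Step 4
Reactants: 7 (4S,5S)-2-[(1R)-1-chloroethyl]-4,5-dicyclohexyl-1,3,2-dioxaborolane; 9 2-bromo-4-(1,3-dioxolan-2-yl)-6-methoxyphenol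
Product: 11 (4S,5S)-2-{(1S)-1-[2-bromo-4-(1,3-dioxolan-2-yl)-6-methoxyphenoxy]ethyl}-4,5-dicyclohexyl-1,3,2-dioxaborolane, via sodium phenolate 10 (not isolated)
Conditions: NaH, THF, 0 °C; then 7, THF–DMSO, rt → 45 °C; chromatography on Et3N-treated silica
Reagents that add atoms: none
Why: Displacement of the chloride of an α-chloro boronic ester by an oxygen nucleophile (Matteson-type substitution through the aryloxy borate and a 1,2-shift, or direct SN2) goes with inversion, so the (R)-chloride should become the (S)-aryl ether that has the C8 geometry of the target and fixes O8 on C4'.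

Step 5
Reactants: 12 5-bromo-1,2,3-trimethoxybenzene
Product: 13 (3,4,5-trimethoxyphenyl)magnesium bromide (THF solution, titrated)
Conditions: Mg turnings, I2 (cat.), THF, 50 °C
Reagents that add atoms: magnesium, [Mg]
Why: Grignard formation by direct insertion of Mg into an aryl bromide is routine for this electron-rich arene.

Step 6
Reactants: 11 (4S,5S)-2-{(1S)-1-[2-bromo-4-(1,3-dioxolan-2-yl)-6-methoxyphenoxy]ethyl}-4,5-dicyclohexyl-1,3,2-dioxaborolane; 4 dichloromethane; 13 (3,4,5-trimethoxyphenyl)magnesium bromide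
Product: 17 (4S,5S)-2-{(1R,2R)-2-[2-bromo-4-(1,3-dioxolan-2-yl)-6-methoxyphenoxy]-1-(3,4,5-trimethoxyphenyl)propyl}-4,5-dicyclohexyl-1,3,2-dioxaborolane, via lithium dichloromethyl borate 14 (not isolated), via α-chloro boronate 15 (not isolated), via bromomagnesium aryl borate 16 (not isolated)
Conditions: 4, n-BuLi, THF, −100 °C (LiCHCl2 made afresh in the flask, as in step 2); add 11; ZnCl2 (1.5 equiv), −100 °C → rt; then 13 (4 equiv, in excess over ZnCl2), −78 °C → rt
Reagents that add atoms: none
Why: (Dichloromethyl)lithium, made afresh in the flask from 4 and n-BuLi, adds to boron of 11 to give borate 14, and on warming with ZnCl2 C8 shifts from boron to the new carbon with retention while one chloride leaves (C7–C8 bond, α-chloro boronate 15); Grignard reagent 13 then adds to boron (borate 16) and the aryl group shifts to C7 anti to the remaining chloride, with inversion (C7–ring A bond). The closest known reaction type is the Matteson homologation of α-alkoxy boronic esters of C2-symmetric diols followed by Grignard displacement, run here in one flask. No ring is closed. The one new stereocentre, C7, is controlled by the (S,S)-diol on boron, which in the ZnCl2-bound borate decides which diastereotopic chloride departs to give (7R)-15, and the stereospecific aryl shift then places boron where O7 will stand, threo to O8. The step needs selection between the two chlorides (secured by the C2-symmetric director together with ZnCl2, which also ties up chloride that could epimerise 15) and a 1,2-shift in preference to loss of the aryloxide from C8, which is favoured because chloride activated by the Zn and Mg Lewis acids is the better leaving group and because the acetal keeps ring B electron-rich and its phenoxide a poor leaving group. The aryl bromide and the dioxolane should be inert to the carbenoid at −100 °C and to 13.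

Step 7
Reactants: 17 (4S,5S)-2-{(1R,2R)-2-[2-bromo-4-(1,3-dioxolan-2-yl)-6-methoxyphenoxy]-1-(3,4,5-trimethoxyphenyl)propyl}-4,5-dicyclohexyl-1,3,2-dioxaborolane
Product: 18 (1R,2R)-2-[2-bromo-4-(1,3-dioxolan-2-yl)-6-methoxyphenoxy]-1-(3,4,5-trimethoxyphenyl)propan-1-ol
Conditions: 30% H2O2, 2 M NaOH, THF, 0 °C → rt
Reagents that add atoms: hydrogen peroxide, OO
Why: Oxidation of a boronic ester by alkaline hydroperoxide moves C7 from boron to oxygen with retention and should give the threo (7R,8R) alcohol, with the diol director recovered.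

Step 8
Reactants: 18 (1R,2R)-2-[2-bromo-4-(1,3-dioxolan-2-yl)-6-methoxyphenoxy]-1-(3,4,5-trimethoxyphenyl)propan-1-ol
Product: 20 (2R,3R)-8-methoxy-2-methyl-3-(3,4,5-trimethoxyphenyl)-2,3-dihydro-1,4-benzodioxine-6-carbaldehyde, via benzodioxane acetal 19 (not isolated)
Conditions: CuI (10 mol%), 3,4,7,8-tetramethyl-1,10-phenanthroline (20 mol%), Cs2CO3, toluene, 110 °C; then 1 M HCl, THF, rt
Reagents that add atoms: water, O
Why: Intramolecular Ullmann-type C–O coupling of the C7 alkoxide with the C3' bromide closes the six-membered dioxane without breaking a bond at C7 or C8, so the threo alcohol becomes the trans ring; the acetal keeps ring B electron-rich during closure so that a Smiles shift of the ring from O8 to O7 is not favoured, and the acid work-up then hydrolyses the dioxolane.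

Step 9
Reactants: 20 (2R,3R)-8-methoxy-2-methyl-3-(3,4,5-trimethoxyphenyl)-2,3-dihydro-1,4-benzodioxine-6-carbaldehyde
Product: 21 ethyl (2E)-3-[(2R,3R)-8-methoxy-2-methyl-3-(3,4,5-trimethoxyphenyl)-2,3-dihydro-1,4-benzodioxin-6-yl]prop-2-enoate
Conditions: (EtO)2P(O)CH2CO2Et, NaH, THF, 0 °C → rt
Reagents that add atoms: triethyl phosphonoacetate, CCOC(=O)CP(=O)(OCC)OCC
Why: Horner–Wadsworth–Emmons olefination of an aromatic aldehyde with a stabilised phosphonate anion should give the (E)-cinnamate.

Step 10
Reactants: 21 ethyl (2E)-3-[(2R,3R)-8-methoxy-2-methyl-3-(3,4,5-trimethoxyphenyl)-2,3-dihydro-1,4-benzodioxin-6-yl]prop-2-enoate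
Product: 22 (2E)-3-[(2R,3R)-8-methoxy-2-methyl-3-(3,4,5-trimethoxyphenyl)-2,3-dihydro-1,4-benzodioxin-6-yl]prop-2-en-1-ol (target)
Conditions: i-Bu2AlH (3 equiv), CH2Cl2, −78 → 0 °C; aqueous KNaC4H4O6 work-up
Reagents that add atoms: none
Why: 1,2-Reduction of an α,β-unsaturated ester by i-Bu2AlH should give the allylic alcohol and leave the alkene, the aryl ethers and both stereocentres untouched.

Compound list
1 | methylboronic acid | CB(O)O | starting material
2 | (1S,2S)-1,2-dicyclohexylethane-1,2-diol | O[C@@H](C1CCCCC1)[C@@H](O)C1CCCCC1 | starting material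
3 | (4S,5S)-4,5-dicyclohexyl-2-methyl-1,3,2-dioxaborolane | CB1O[C@@H](C2CCCCC2)[C@H](C2CCCCC2)O1 | intermediate
4 | dichloromethane | ClCCl | starting material
5 | (dichloromethyl)lithium | [Li]C(Cl)Cl | intermediate
6 | lithium (4S,5S)-4,5-dicyclohexyl-2-(dichloromethyl)-2-methyl-1,3,2-dioxaborolan-2-uide | [Li+].C[B-]1(C(Cl)Cl)O[C@@H](C2CCCCC2)[C@H](C2CCCCC2)O1 | intermediate
7 | (4S,5S)-2-[(1R)-1-chloroethyl]-4,5-dicyclohexyl-1,3,2-dioxaborolane | C[C@H](Cl)B1O[C@@H](C2CCCCC2)[C@H](C2CCCCC2)O1 | intermediate
8 | 5-bromovanillin (3-bromo-4-hydroxy-5-methoxybenzaldehyde) | COc1cc(C=O)cc(Br)c1O | starting material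
9 | 2-bromo-4-(1,3-dioxolan-2-yl)-6-methoxyphenol | COc1cc(C2OCCO2)cc(Br)c1O | intermediate
10 | sodium 2-bromo-4-(1,3-dioxolan-2-yl)-6-methoxyphenolate | [Na+].COc1cc(C2OCCO2)cc(Br)c1[O-] | intermediate
11 | (4S,5S)-2-{(1S)-1-[2-bromo-4-(1,3-dioxolan-2-yl)-6-methoxyphenoxy]ethyl}-4,5-dicyclohexyl-1,3,2-dioxaborolane | C[C@@H](Oc1c(Br)cc(C2OCCO2)cc1OC)B1O[C@@H](C2CCCCC2)[C@H](C2CCCCC2)O1 | intermediate
12 | 5-bromo-1,2,3-trimethoxybenzene | COc1cc(Br)cc(OC)c1OC | starting material
13 | (3,4,5-trimethoxyphenyl)magnesium bromide | COc1cc([Mg]Br)cc(OC)c1OC | intermediate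
14 | lithium (4S,5S)-2-{(1S)-1-[2-bromo-4-(1,3-dioxolan-2-yl)-6-methoxyphenoxy]ethyl}-4,5-dicyclohexyl-2-(dichloromethyl)-1,3,2-dioxaborolan-2-uide | [Li+].C[C@@H](Oc1c(Br)cc(C2OCCO2)cc1OC)[B-]1(C(Cl)Cl)O[C@@H](C2CCCCC2)[C@H](C2CCCCC2)O1 | intermediate
15 | (4S,5S)-2-{(1R,2R)-2-[2-bromo-4-(1,3-dioxolan-2-yl)-6-methoxyphenoxy]-1-chloropropyl}-4,5-dicyclohexyl-1,3,2-dioxaborolane | C[C@@H](Oc1c(Br)cc(C2OCCO2)cc1OC)[C@H](Cl)B1O[C@@H](C2CCCCC2)[C@H](C2CCCCC2)O1 | intermediate
16 | bromomagnesium (4S,5S)-2-{(1R,2R)-2-[2-bromo-4-(1,3-dioxolan-2-yl)-6-methoxyphenoxy]-1-chloropropyl}-4,5-dicyclohexyl-2-(3,4,5-trimethoxyphenyl)-1,3,2-dioxaborolan-2-uide | C[C@@H](Oc1c(Br)cc(C2OCCO2)cc1OC)[C@H](Cl)[B-]1(c2cc(OC)c(OC)c(OC)c2)O[C@@H](C2CCCCC2)[C@H](C2CCCCC2)O1.Br[Mg+] | intermediate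
17 | (4S,5S)-2-{(1R,2R)-2-[2-bromo-4-(1,3-dioxolan-2-yl)-6-methoxyphenoxy]-1-(3,4,5-trimethoxyphenyl)propyl}-4,5-dicyclohexyl-1,3,2-dioxaborolane | COc1cc([C@H]([C@@H](C)Oc2c(Br)cc(C3OCCO3)cc2OC)B2O[C@@H](C3CCCCC3)[C@H](C3CCCCC3)O2)cc(OC)c1OC | intermediate
18 | (1R,2R)-2-[2-bromo-4-(1,3-dioxolan-2-yl)-6-methoxyphenoxy]-1-(3,4,5-trimethoxyphenyl)propan-1-ol | COc1cc([C@H]([C@@H](C)Oc2c(Br)cc(C3OCCO3)cc2OC)O)cc(OC)c1OC | intermediate
19 | (2R,3R)-7-(1,3-dioxolan-2-yl)-5-methoxy-3-methyl-2-(3,4,5-trimethoxyphenyl)-2,3-dihydro-1,4-benzodioxine | COc1cc([C@H]2Oc3cc(C4OCCO4)cc(OC)c3O[C@@H]2C)cc(OC)c1OC | intermediate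
20 | (2R,3R)-8-methoxy-2-methyl-3-(3,4,5-trimethoxyphenyl)-2,3-dihydro-1,4-benzodioxine-6-carbaldehyde | COc1cc([C@H]2Oc3cc(C=O)cc(OC)c3O[C@@H]2C)cc(OC)c1OC | intermediate
21 | ethyl (2E)-3-[(2R,3R)-8-methoxy-2-methyl-3-(3,4,5-trimethoxyphenyl)-2,3-dihydro-1,4-benzodioxin-6-yl]prop-2-enoate | COc1cc([C@H]2Oc3cc(/C=C/C(=O)OCC)cc(OC)c3O[C@@H]2C)cc(OC)c1OC | intermediate
22 | (2E)-3-[(2R,3R)-8-methoxy-2-methyl-3-(3,4,5-trimethoxyphenyl)-2,3-dihydro-1,4-benzodioxin-6-yl]prop-2-en-1-ol | COc1cc([C@H]2Oc3cc(/C=C/CO)cc(OC)c3O[C@@H]2C)cc(OC)c1OC | target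

Total step count: 10. Longest linear sequence: 8 steps (steps 1, 2, 4, 6, 7, 8, 9 and 10, from methylboronic acid); steps 3 and 5 are short side branches.

Steps most likely to fail

Step 6 (key step). The aryloxide on C8 may be lost by β-elimination from one of the borates or from the Lewis-acid-bound α-chloro boronate, in competition with the 1,2-shifts. Chloride-induced epimerisation at C7 may erode the selection between the two chlorides, and part of the Grignard reagent is consumed by ZnCl2. The fallback sets out from 11 and keeps only the first half of the step. The insertion is run as before to α-chloro boronate 15, which instead of being arylated is oxidised (H2O2, aqueous NaHCO3, THF, 0 °C) to (2R)-2-[2-bromo-4-(1,3-dioxolan-2-yl)-6-methoxyphenoxy]propanal F1. Grignard reagent 13 is then added to F1 in the presence of MgBr2·OEt2 in CH2Cl2–Et2O at −78 °C. Under chelation control the five-membered chelate between the carbonyl oxygen and O8 is attacked anti to the methyl group, which should give the threo alcohol and bring the route back at 18. The C7–ring A bond is thus made by carbonyl addition, and no aryl borate with an aryloxide β to boron is involved.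

Step 4. The hindered, weakly nucleophilic 2,6-disubstituted phenoxide may substitute slowly, so that chloride-induced epimerisation at C8 or dehydrochlorination of 7 competes. The fallback leaves boron chemistry for C8 and sets out from phenol 9. A Mitsunobu reaction with ethyl (S)-lactate (PPh3, DIAD, THF, 0 °C → rt) should give, with inversion, ethyl (2R)-2-[2-bromo-4-(1,3-dioxolan-2-yl)-6-methoxyphenoxy]propanoate F2. Reduction with i-Bu2AlH (toluene, −78 °C) leads to aldehyde F1, and the chelation-controlled addition of 13 described above brings the route back at 18.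

Step 8. The C–O coupling of the hindered secondary benzylic alkoxide may be sluggish, with reductive loss of bromine or oxidation of the carbinol to the ketone taking over. The fallback closes the ring at C7 instead of at C3' and sets out from 18. Bromine–lithium exchange on the alkoxide (n-BuLi, 2.2 equiv, THF, −78 °C), trapping with B(OMe)3 and oxidation (H2O2, NaOH) should give (1R,2R)-2-[4-(1,3-dioxolan-2-yl)-2-hydroxy-6-methoxyphenoxy]-1-(3,4,5-trimethoxyphenyl)propan-1-ol F3. Treatment with p-TsOH·H2O in wet toluene at 60 °C ionises the benzylic C7–OH. The C3' phenol should then close the dioxane under thermodynamic control to the trans (diequatorial) isomer, with C8 untouched, while the same acid frees the aldehyde, so the route is rejoined at 20.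

Further compounds
F1 | step 6 | (2R)-2-[2-bromo-4-(1,3-dioxolan-2-yl)-6-methoxyphenoxy]propanal | C[C@@H](Oc1c(Br)cc(C2OCCO2)cc1OC)C=O
F2 | step 4 | ethyl (2R)-2-[2-bromo-4-(1,3-dioxolan-2-yl)-6-methoxyphenoxy]propanoate | C[C@@H](Oc1c(Br)cc(C2OCCO2)cc1OC)C(=O)OCC
F3 | step 8 | (1R,2R)-2-[4-(1,3-dioxolan-2-yl)-2-hydroxy-6-methoxyphenoxy]-1-(3,4,5-trimethoxyphenyl)propan-1-ol | COc1cc([C@H]([C@@H](C)Oc2c(O)cc(C3OCCO3)cc2OC)O)cc(OC)c1OC
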